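At the last reading of the delta run, 80.0 min, starting material stood at 23.3 % and target at 16.0 %, and the meeting began from there.

| flask | starting material | partner | protic impurity | remark | time |
|---|---|---|---|---|---|
| delta | 0.010 M | 0.019 M | 4 mM | run made earlier |  |
| flask | 0.020 M | 0.0190 M | 4.00 mM |  | 12 h |

- delta (time / min: target / %, starting material / %): 6.00: 0.5, 87.0; 8.00: 0, 83.7; 12.0: 2.6, 75.0; 20.0: 2.3, 66.3; 30.0: 6.9, 54.2; 50.0: 11.1, 38.7; 80.0: 16.0, 23.3

(scatter of a reading: 1 percentage point)

* the best time, 12 h at the latest, for target
* the amount of target, in percent of the starting material charged, at that time

The first speaker proposed replacing the curved fall of starting material by one mean rate, read between the first and last readings, which gives a mean life of 56.2 min. She called 2.3 mean lives, 2.15 h, the clearing time, since on that mean rate 10.0 % of the starting material is then reckoned to remain, and she put her estimate of the best time of the flask there.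

The second speaker tested what the mean hides. The readings up to 30.0 min give a clearing time of 1.94 h, and the later readings give 2.27 h, so he reported that as the error of the reckoning.

A third speaker objected that the fall might follow partner. Partner charged beyond the protic impurity is 75.0 % of the starting material charged in the flask against 150 % in the delta run. The meeting kept the clearing time as its bet, but expected the flask's peak of target to stay under the 16.0 % of the last delta reading.

The forecast gives 18 % at 5 h, on the ground that “Partner is about 95–99% gone by 4–6 h, so target then stops growing”.

The flask gives 13.4 % at 2.23 h.

    starting material ⇌ tautomer (K = 1.50, k = 0.0160 min⁻¹)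
    starting material + partner → isomer of the product A (k = 0.450 L mol⁻¹ min⁻¹)
    partner + tautomer → target (k = 1.20 L mol⁻¹ min⁻¹)
    target ⇌ isomer of the product B (K = 1.60, k = 0.00510 min⁻¹)
    tautomer → side product (k = 0.0220 min⁻¹)
    partner + protic impurity → quenched reagent (k = 5.20 L mol⁻¹ min⁻¹)

In the flask the best time of 2.23 h sits by the clearing time of 2.15 h, with 12.2 % of the starting material left, and a flask with half the protic impurity has its best time at 2.20 h, also by the clearing time, which was read from the delta readings and has no term for the impurity charged. At 0.627 h tautomer was turning into side product 1.8 times as fast as it went on with partner to target. At the best time the flask held 36.7 % side product against 13.4 % target, and at 12.0 h it held 49.5 % against 8.84 %.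

The earlier runs and the new flask are calculated on assumed constants, noise included.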